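The route rests on breaking the C8–C14 bond of aromatic ring C and folding C11–C14 back into a cyclobutenone. Ring C is a hexasubstituted hydroquinone in which C11–OH, C12–OMe, C13–isopropyl and C14–OH stand in a row, which is the substituent order of a squarate-derived four-membered ring. Heating a 4-cyclohexenyl-4-hydroxy-3-methoxy-2-isopropylcyclobutenone opens the strained ring to a dienylketene that recloses onto C8. Ring C therefore appears with all four substituents in place in one reagent-free operation. The precursor carries ring B as a cyclohexene with C5 and C10 already set and with C7 and C3 masked as silyl ethers. It comes from an alkenyllithium and an isopropyl methoxy cyclobutenedione.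

Key step: step 10

Remarks before the steps
- **Numbering:** abietane numbering is used throughout. C5 bears the isopropenyl group. C10 bears the methyl group and the C1–C2–C3 chain. Ring B is C5–C10. Ring C is C8, C9 and C11–C14.
- **Structure of the enone starting material:** it is the six-membered ring, CC1=CCCCC1=O. The shorter string CC1=CCCC1=O would be 2-methylcyclopent-2-en-1-one and could not give six-membered ring B.
- **Assumption:** the sense of induction of the copper/diphosphine catalyst on this enone has to be assigned in a pilot run. Both ligand antipodes are sold, and the one that gives 5S is used.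
- **Epimer mixtures:** C7 and the carbinol carbon C11 are carried as epimer mixtures. Both centres disappear later, C11 in step 10 and C7 in step 12.

Step 1
Reactants: 1 2-methylcyclohex-2-en-1-one; 2 isopropenylmagnesium bromide; 3 allyl bromide
Product: 5 (2S,3S)-2-allyl-2-methyl-3-(prop-1-en-2-yl)cyclohexan-1-one, via magnesium enolate 4 (not isolated)
Conditions: CuBr·SMe2 (5 mol %), Josiphos ligand 1-[2-(diphenylphosphino)ferrocenyl]ethyldicyclohexylphosphine (6 mol %, antipode per the assumption), 2 (1.2 equiv), 2-MeTHF, −78 °C; then 3 (3 equiv), DMPU, −78 → 0 °C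
Reagents that add atoms: isopropenylmagnesium bromide 2, C=C(C)[Mg]Br; allyl bromide 3, C=CCBr
Why: Copper-catalysed asymmetric conjugate addition sets C5 under ligand control, and the regiodefined enolate 4, whose isopropenyl group sits pseudoaxial to avoid the C10 methyl, should be allylated on the opposite face, which sets C10 with allyl trans and methyl cis to the isopropenyl group (tandem conjugate addition–enolate alkylation).

Step 2
Reactants: 5 (2S,3S)-2-allyl-2-methyl-3-(prop-1-en-2-yl)cyclohexan-1-one
Product: 7 (5S,6S)-6-allyl-6-methyl-5-(prop-1-en-2-yl)cyclohex-2-en-1-one, via lithium enolate 6 (not isolated)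
Conditions: LiN(i-Pr)2 (LDA, commercial solution, 1.1 equiv), THF, −78 °C; then N-tert-butylbenzenesulfinimidoyl chloride (1.2 equiv), −78 °C
Reagents that add atoms: none
Why: Only C8 carries enolisable hydrogens, so enolate 6 forms alone, attacks the sulfur reagent and loses the sulfenamide by syn elimination at low temperature (Mukaiyama dehydrogenation), with no palladium salt present that could cyclise an enol ether onto the allyl group.

Step 3
Reactants: 7 (5S,6S)-6-allyl-6-methyl-5-(prop-1-en-2-yl)cyclohex-2-en-1-one
Product: 8 (2S,3S)-2-allyl-2-methyl-5-(pinacolatoboryl)-3-(prop-1-en-2-yl)cyclohexan-1-one (C7 epimers)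
Conditions: CuCl (5 mol %), bis[2-(diphenylphosphino)phenyl] ether (DPEphos, 5 mol %), NaOt-Bu (10 mol %), B2pin2 (1.1 equiv), MeOH (2 equiv), THF, rt
Reagents that add atoms: bis(pinacolato)diboron (B2pin2), CC1(C)OB(OC1(C)C)B1OC(C)(C)C(C)(C)O1
Why: A phosphine-ligated copper boryl species adds to the electron-poor C7 of the enone far faster than to the two isolated alkenes and methanol releases the ketone (copper-catalysed conjugate borylation), and the C7 configuration does not matter because this carbon ends as a ketone.

Step 4
Reactants: 8 (2S,3S)-2-allyl-2-methyl-5-(pinacolatoboryl)-3-(prop-1-en-2-yl)cyclohexan-1-one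
Product: 10 (2S,3S)-5-hydroxy-2-(3-hydroxypropyl)-2-methyl-3-(prop-1-en-2-yl)cyclohexan-1-one (C7 epimers), via catechol boronate 9 (not isolated)
Conditions: RhCl(PPh3)3 (2 mol %), catecholborane (1.3 equiv), THF, 0 °C → rt; then NaBO3·4H2O, THF/H2O, rt
Reagents that add atoms: sodium perborate (both new oxygen atoms), [Na+].[Na+].O[B-]1(O)OO[B-](O)(O)OO1; catecholborane (boron and catecholate of 9 only), B1Oc2ccccc2O1
Why: Rhodium-catalysed hydroboration takes the monosubstituted alkene in preference to both the 1,1-disubstituted isopropenyl group and the hindered ketone, a distinction that uncatalysed dialkylboranes draw less reliably, puts boron on terminal C3, and mild perborate then turns both C–B bonds into C–OH with retention and without retro-aldol cleavage.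

Step 5
Reactants: 10 (2S,3S)-5-hydroxy-2-(3-hydroxypropyl)-2-methyl-3-(prop-1-en-2-yl)cyclohexan-1-one
Product: 11 C3/C7 bis(tert-butyldimethylsilyl) ether of 10
Conditions: TBSCl (2.5 equiv), imidazole (5 equiv), DMF, rt
Reagents that add atoms: tert-butyldimethylsilyl chloride (TBSCl), CC(C)(C)[Si](C)(C)Cl
Why: Standard silylation caps the primary and the secondary hydroxyl in one operation, draws any C3–O–C9 lactol back to the open keto form and installs two groups that can leave together in step 11.

Step 6
Reactants: 11 C3/C7 bis(tert-butyldimethylsilyl) ether of 10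
Product: 13 C9 enol triflate of 11 (C8=C9 alkene), via potassium enolate 12 (not isolated)
Conditions: KN(SiMe3)2 (KHMDS, 1.1 equiv), THF, −78 °C; then Comins' reagent (1.2 equiv), −78 °C
Reagents that add atoms: Comins' reagent, N-(5-chloropyridin-2-yl)bis(trifluoromethanesulfonimide), FC(F)(F)S(=O)(=O)N(c1ccc(Cl)cn1)S(=O)(=O)C(F)(F)F
Why: C10 is quaternary, so only the C8–C9 enolate 12 can form, and the very reactive triflating agent should trap it at −78 °C before the C7 silyloxy group can be expelled (kinetic enol triflate formation), which is a gentler entry than a hot hydrazone condensation that could lose the β-silyloxy group and close a pyrazoline.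

Step 7
Reactants: 13 C9 enol triflate of 11
Product: 14 C9 alkenyl iodide (5S,10S; C7 epimers)
Conditions: Ni(cod)2 (10 mol %), NaI (2 equiv), DMA/THF 1:3, rt
Reagents that add atoms: sodium iodide, [Na+].[I-]
Why: Zerovalent nickel inserts into the C9–O bond, exchanges triflate for iodide and releases the alkenyl iodide at room temperature (nickel-catalysed halogenation of enol triflates), conditions that leave silyl ethers and the isopropenyl group alone.

Step 8
Reactants: 15 dimethyl squarate; 16 isopropylmagnesium chloride
Product: 18 3-isopropyl-4-methoxycyclobut-3-ene-1,2-dione, via squarate carbinol 17 (not isolated)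
Conditions: 16 (1.05 equiv), THF, −78 °C; 1 M HCl quench; crude 17, conc. HCl (cat.), CH2Cl2, rt
Reagents that add atoms: isopropylmagnesium chloride 16, CC(C)[Mg]Cl; water (its oxygen ends in the new carbonyl while the carbinol oxygen leaves as water), O
Why: 1,2-Addition of the Grignard reagent to one squarate carbonyl gives carbinol 17, and acid then ionises the hydroxyl, water adds to the methoxy-stabilised cation and methanol is lost (the standard squarate-to-alkylcyclobutenedione sequence).

Step 9
Reactants: 14 C9 alkenyl iodide; 18 3-isopropyl-4-methoxycyclobut-3-ene-1,2-dione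
Product: 20 (5S,10S)-4-(ring-B cyclohexenyl)-4-hydroxy-2-isopropyl-3-methoxycyclobut-2-en-1-one (epimers at C7 and C11), via alkenyllithium 19 (not isolated)
Conditions: t-BuLi (2.0 equiv), Et2O, −78 °C; cannulated into 18 (1.2 equiv), THF, −78 °C; AcOH (1.1 equiv) quench at −78 °C
Reagents that add atoms: none
Why: Iodine–lithium exchange gives 19 with lithium trans to C7 across the ring alkene, so no silyl migration is open to it, and 19 should add to the carbonyl next to the methoxy-bearing carbon because the other carbonyl is deactivated as a vinylogous ester (1,2-addition of an organolithium to a cyclobutenedione), the new carbinol centre being of no consequence.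

Step 10
Reactants: 20 (5S,10S)-4-(ring-B cyclohexenyl)-4-hydroxy-2-isopropyl-3-methoxycyclobut-2-en-1-one
Product: 23 (5S,10S)-11,14-hydroquinone bearing C7-OTBS and C3-OTBS, via dienylketene 21 (not isolated), via cyclohexadienone 22 (not isolated)
Conditions: degassed PhMe (0.01 M), 110 °C, Ar, base-washed glassware
Reagents that add atoms: none
Why: Heating breaks the C11–C14 bond in a conrotatory four-electron opening in which the donor hydroxyl turns outward and the cyclohexenyl group inward, so dienylketene 21 forms with ketene carbon C14 held next to C8. A disrotatory six-electron electrocyclisation then forms C8–C14 and closes six-membered ring C as cyclohexadienone 22, whose C8 hydrogen moves to oxygen to give the aromatic hydroquinone; this is the Moore rearrangement of 4-alkenyl-4-hydroxycyclobutenones. No lasting stereocentre is created, since C8 of 22 is transient and both carbinol epimers converge, while C5, C7 and C10 take no part. The selectivities needed are torquoselectivity, secured by the strong outward preference of the oxygen donor on C11, and the order of the ring substituents, which is already fixed in 20 because the carbinol carbon stands next to the methoxy carbon. Relief of ring strain and aromatisation should drive the sequence under neutral conditions that leave the silyl ethers and the isopropenyl group untouched.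

Step 11
Reactants: 23 (5S,10S)-11,14-hydroquinone bearing C7-OTBS and C3-OTBS
Product: 24 (5S,10S)-3,7,11,14-tetrahydroxy compound (hydroquinone diol; C7 epimers)
Conditions: TBAF/AcOH (1:1, 4 equiv), THF, Ar, 0 °C → rt; used crude
Reagents that add atoms: none
Why: Buffered fluoride cleaves both silyl ethers at neutral pH, which avoids acid ionisation of the very electron-rich C7 benzylic position, and any adventitious air oxidation of ring C is harmless because step 12 oxidises it anyway.

Step 12
Reactants: 24 (5S,10S)-3,7,11,14-tetrahydroxy compound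
Product: 27 (5S,10S)-7-oxo-11,14-quinone 3-carboxylic acid, via quinone diol 25 (not isolated), via quinone keto aldehyde 26 (not isolated)
Conditions: 2-azaadamantane N-oxyl (AZADO, 10 mol %), PhI(OAc)2 (4.5 equiv), MeCN/pH 7 phosphate buffer, 0 °C → rt
Reagents that add atoms: water, O
Why: PhI(OAc)2 first takes ring C to quinone 25, which shields the ring and switches off C7 ionisation, and the unhindered oxoammonium ion from AZADO then oxidises the C7 carbinol to the ketone and C3 by way of aldehyde 26 and its hydrate to the acid (nitroxyl/hypervalent iodine oxidation), the isopropenyl group being inert to both oxidants.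

Step 13
Reactants: 27 (5S,10S)-7-oxo-11,14-quinone 3-carboxylic acid
Product: 28 CNP0249049.1, (5S,10S)-11,14-dihydroxy-12-methoxy-7-oxo-3,4-seco-abieta-4(18),8,11,13-tetraen-3-oic acid
Conditions: Na2S2O4 (5 equiv), THF/H2O, Ar, rt; then pH 3
Reagents that add atoms: none
Why: Dithionite delivers two electrons to the fully substituted acylquinone and gives the hydroquinone, which is stabilised by the hydrogen bond from C14–OH to the C7 ketone, while ketone, alkene and acid are not reduced (standard quinone reduction).

Compound list
1 | 2-methylcyclohex-2-en-1-one | CC1=CCCCC1=O | starting material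
2 | isopropenylmagnesium bromide | C=C(C)[Mg]Br | starting material
3 | allyl bromide | C=CCBr | starting material
4 | bromomagnesium (S)-2-methyl-3-(prop-1-en-2-yl)cyclohex-1-en-1-olate | C=C(C)[C@@H]1CCCC(O[Mg]Br)=C1C | intermediate
5 | (2S,3S)-2-allyl-2-methyl-3-(prop-1-en-2-yl)cyclohexan-1-one; allyl trans and methyl cis to the isopropenyl group | C=C(C)[C@@H]1CCCC(=O)[C@@]1(C)CC=C | intermediate
6 | lithium C8=C9 enolate of 5 | C=C(C)[C@@H]1CCC=C(O[Li])[C@@]1(C)CC=C | intermediate
7 | (5S,6S)-6-allyl-6-methyl-5-(prop-1-en-2-yl)cyclohex-2-en-1-one | C=C(C)[C@@H]1CC=CC(=O)[C@@]1(C)CC=C | intermediate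
8 | (2S,3S)-2-allyl-2-methyl-5-(4,4,5,5-tetramethyl-1,3,2-dioxaborolan-2-yl)-3-(prop-1-en-2-yl)cyclohexan-1-one, epimers at C7 | C=C(C)[C@@H]1CC(B2OC(C)(C)C(C)(C)O2)CC(=O)[C@@]1(C)CC=C | intermediate
9 | compound 8 with the allyl group turned into a 3-(1,3,2-benzodioxaborol-2-yl)propyl chain | C=C(C)[C@@H]1CC(B2OC(C)(C)C(C)(C)O2)CC(=O)[C@@]1(C)CCCB1Oc2ccccc2O1 | intermediate
10 | (2S,3S)-5-hydroxy-2-(3-hydroxypropyl)-2-methyl-3-(prop-1-en-2-yl)cyclohexan-1-one, epimers at C7 | C=C(C)[C@@H]1CC(O)CC(=O)[C@@]1(C)CCCO | intermediate
11 | bis(tert-butyldimethylsilyl) ether of 10 (C3-OTBS, C7-OTBS, C9 ketone) | C=C(C)[C@@H]1CC(O[Si](C)(C)C(C)(C)C)CC(=O)[C@@]1(C)CCCO[Si](C)(C)C(C)(C)C | intermediate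
12 | potassium C8=C9 enolate of 11 | C=C(C)[C@@H]1CC(O[Si](C)(C)C(C)(C)C)C=C(O[K])[C@@]1(C)CCCO[Si](C)(C)C(C)(C)C | intermediate
13 | (5S,6S)-3-(TBSO)-6-[3-(TBSO)propyl]-6-methyl-5-(prop-1-en-2-yl)cyclohex-1-en-1-yl trifluoromethanesulfonate, epimers at C7 | C=C(C)[C@@H]1CC(O[Si](C)(C)C(C)(C)C)C=C(OS(=O)(=O)C(F)(F)F)[C@@]1(C)CCCO[Si](C)(C)C(C)(C)C | intermediate
14 | corresponding C9 alkenyl iodide (5S,10S), epimers at C7 | C=C(C)[C@@H]1CC(O[Si](C)(C)C(C)(C)C)C=C(I)[C@@]1(C)CCCO[Si](C)(C)C(C)(C)C | intermediate
15 | dimethyl squarate | COC1=C(OC)C(=O)C1=O | starting material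
16 | isopropylmagnesium chloride | CC(C)[Mg]Cl | starting material
17 | 4-hydroxy-4-isopropyl-2,3-dimethoxycyclobut-2-en-1-one | COC1=C(OC)C(O)(C(C)C)C1=O | intermediate
18 | 3-isopropyl-4-methoxycyclobut-3-ene-1,2-dione | COC1=C(C(C)C)C(=O)C1=O | intermediate
19 | C9 alkenyllithium derived from 14 | C=C(C)[C@@H]1CC(O[Si](C)(C)C(C)(C)C)C=C([Li])[C@@]1(C)CCCO[Si](C)(C)C(C)(C)C | intermediate
20 | cyclobutenone carbinol: 4-hydroxy-2-isopropyl-3-methoxycyclobut-2-en-1-one bearing at C4 the ring-B cyclohex-1-enyl group (bond C9–C11; C7-OTBS, 5S isopropenyl, 10S methyl and 3-TBSO-propyl), epimers at C7 and C11 | C=C(C)[C@@H]1CC(O[Si](C)(C)C(C)(C)C)C=C([C@@]1(C)CCCO[Si](C)(C)C(C)(C)C)C1(O)C(OC)=C(C(C)C)C1=O | intermediate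
21 | dienylketene O=C14=C13(i-Pr)–C12(OMe)=C11(OH)–C9=C8, with C9 and C13 cis on the C11=C12 bond | C=C(C)[C@@H]1CC(O[Si](C)(C)C(C)(C)C)C=C([C@@]1(C)CCCO[Si](C)(C)C(C)(C)C)/C(O)=C(OC)\C(C(C)C)=C=O | intermediate
22 | ring-C cyclohexa-2,4-dienone (C14 ketone, C8–H, C11 enol) | C=C(C)[C@@H]1CC(O[Si](C)(C)C(C)(C)C)C2C(=O)C(C(C)C)=C(OC)C(O)=C2[C@@]1(C)CCCO[Si](C)(C)C(C)(C)C | intermediate
23 | (5S,10S)-11,14-dihydroxy-12-methoxy-13-isopropyl arene with C7-OTBS and C3-OTBS, epimers at C7 | C=C(C)[C@@H]1CC(O[Si](C)(C)C(C)(C)C)c2c(O)c(C(C)C)c(OC)c(O)c2[C@@]1(C)CCCO[Si](C)(C)C(C)(C)C | intermediate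
24 | (5S,10S)-hydroquinone diol (C3-OH, C7-OH, C11-OH, C14-OH), epimers at C7 | C=C(C)[C@@H]1CC(O)c2c(O)c(C(C)C)c(OC)c(O)c2[C@@]1(C)CCCO | intermediate
25 | (5S,10S)-11,14-quinone with C7-OH and C3-OH | C=C(C)[C@@H]1CC(O)C2=C(C(=O)C(OC)=C(C(C)C)C2=O)[C@@]1(C)CCCO | intermediate
26 | (5S,10S)-7-oxo-11,14-quinone 3-aldehyde | C=C(C)[C@@H]1CC(=O)C2=C(C(=O)C(OC)=C(C(C)C)C2=O)[C@@]1(C)CCC=O | intermediate
27 | (5S,10S)-7-oxo-11,14-quinone 3-carboxylic acid | C=C(C)[C@@H]1CC(=O)C2=C(C(=O)C(OC)=C(C(C)C)C2=O)[C@@]1(C)CCC(=O)O | intermediate
28 | CNP0249049.1, (5S,10S)-11,14-dihydroxy-12-methoxy-7-oxo-3,4-seco-abieta-4(18),8,11,13-tetraen-3-oic acid | C=C(C)[C@@H]1CC(=O)c2c(O)c(C(C)C)c(OC)c(O)c2[C@@]1(C)CCC(=O)O | target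

Total step count: 13. Longest linear sequence: 12 (steps 1–7 and 9–13). Step 8 is a one-step side branch.

Steps most likely to fail

**Step 10.**
- What may go wrong: the six-electron closure next to quaternary C10 may be slow. The enol of the ketene intermediate could then tautomerise, or its free hydroxyl could capture the ketene. The electron-rich free hydroquinone could also be lost through autoxidation or through ionisation at C7 at the bath temperature.
- Fallback, from 20 back to 24: the tertiary hydroxyl of 20 is capped with TESOTf and 2,6-lutidine in CH2Cl2 at −78 → 0 °C to give the carbinol triethylsilyl ether F1. Thermolysis of this 4-silyloxycyclobutenone is a known variant of the same ring expansion. It should give the C11 triethylsilyl ether of the hydroquinone F2. In F2 the C11 oxygen can neither tautomerise nor acylate, and the arene is much harder to oxidise. The buffered fluoride of step 11 then removes all three silyl groups and the route is rejoined at 24.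

**Step 9.**
- What may go wrong: the halogen–lithium exchange may be incomplete or unclean. Surplus tert-butyllithium may compete for the dione. Attack of the neopentyl-type alkenyl anion may be so slow that electron transfer or displacement of methoxide takes over.
- Fallback, from 13 back to 20, which also makes step 7 unnecessary: Stille-type stannylation of 13 (Pd(PPh3)4, LiCl, Me3SnSnMe3, THF, 65 °C) gives the alkenyl trimethylstannane F3. Tin–lithium exchange with exactly one equivalent of MeLi in THF at −78 °C produces 19 without any excess alkyllithium. Transfer to anhydrous CeCl3 gives the alkenylcerium dichloride F4. This nucleophile is less basic and more oxophilic, of the kind known for clean 1,2-addition to crowded or easily reduced carbonyl groups. Addition to 18 and protonation with AcOH gives 20.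

**Step 1.**
- What may go wrong: the copper catalyst may show poor facial selectivity on an α-substituted enone with an alkenyl Grignard reagent. Allylation of the hindered magnesium enolate may also be sluggish.
- Fallback, from 1 back to 5, which replaces asymmetric induction by resolution and the one-pot trapping by a stepwise one: ligand-free CuBr·SMe2 (10 mol %), 2 and TMSCl in THF at −78 °C give the racemic trimethylsilyl enol ether F5. MeLi in THF at 0 °C regenerates the regiodefined racemic lithium enolate F6. Treatment with 3 and DMPU gives the trans-allylated ketone as the racemate, that is 5 together with its mirror image F7. Preparative supercritical-fluid chromatography on a polysaccharide chiral stationary phase then delivers 5.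

Further compounds
F1 | step 10 | carbinol triethylsilyl ether of 20 | C=C(C)[C@@H]1CC(O[Si](C)(C)C(C)(C)C)C=C([C@@]1(C)CCCO[Si](C)(C)C(C)(C)C)C1(O[Si](CC)(CC)CC)C(OC)=C(C(C)C)C1=O
F2 | step 10 | C11 triethylsilyl ether of hydroquinone 23 | C=C(C)[C@@H]1CC(O[Si](C)(C)C(C)(C)C)c2c(O)c(C(C)C)c(OC)c(O[Si](CC)(CC)CC)c2[C@@]1(C)CCCO[Si](C)(C)C(C)(C)C
F3 | step 9 | C9 alkenyl trimethylstannane | C=C(C)[C@@H]1CC(O[Si](C)(C)C(C)(C)C)C=C([Sn](C)(C)C)[C@@]1(C)CCCO[Si](C)(C)C(C)(C)C
F4 | step 9 | C9 alkenylcerium dichloride | C=C(C)[C@@H]1CC(O[Si](C)(C)C(C)(C)C)C=C([Ce](Cl)Cl)[C@@]1(C)CCCO[Si](C)(C)C(C)(C)C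
F5 | step 1 | racemic 2-methyl-3-(prop-1-en-2-yl)-1-(trimethylsilyloxy)cyclohex-1-ene | C=C(C)C1CCCC(O[Si](C)(C)C)=C1C
F6 | step 1 | racemic lithium 2-methyl-3-(prop-1-en-2-yl)cyclohex-1-en-1-olate | C=C(C)C1CCCC(O[Li])=C1C
F7 | step 1 | (2R,3R)-2-allyl-2-methyl-3-(prop-1-en-2-yl)cyclohexan-1-one, mirror image of 5 | C=C(C)[C@H]1CCCC(=O)[C@]1(C)CC=C
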